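Locants follow the germacrane skeleton: carbocycle C1–C10, lactone C6–O–C12 with C11=C13 on C7, ester C14 on C10, C15 on C4. The route rests on opening the ten-membered ring at C1–C2, because C1 is the sp2 β-carbon of the C1=C10 enoate and C2 is an unactivated CH2. In one operation, hydroboration of a C2=C3 vinyl group and palladium-catalysed coupling with a geometrically defined C1 enol triflate form C1–C2, close the carbocycle onto the preformed trans α-methylene-γ-lactone and transfer the alkene geometry. The precursor is the open-chain lactone carrying the C4 vinyl group, the C15 silyl ether, the C8 isobutyrate and the (E)-enol triflate whose OTf is cis to C9.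

Key step: step 14

Remark: compound 4 is taken as a catalogue chemical; 6 and 16 are drawn as single tautomers although a cyclic hemiketal and an enol are also present.

Step 1
Reactants: 1 furan-2(5H)-one; 2 potassium vinyltrifluoroborate
Product: 3 (4R)-4-ethenyloxolan-2-one
Conditions: [Rh(cod)Cl]2 (cat.), (R)-BINAP, toluene/H2O, 90 °C
Reagents that add atoms: none
Why: Rhodium-catalysed asymmetric conjugate addition (Hayashi–Miyaura type) of the vinyl group to the butenolide, in which the (R)-BINAP–rhodium vinyl species should select the enantioface that gives C4 as R, by analogy with cyclic enones and unsaturated lactones.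

Step 2
Reactants: 3 (4R)-4-ethenyloxolan-2-one; 4 1-methoxy-4-[(prop-2-yn-1-yloxy)methyl]benzene
Product: 6 (6R)-6-(hydroxymethyl)-1-[(4-methoxyphenyl)methoxy]oct-7-en-2-yn-4-one, via lithium alkynide 5 (not isolated)
Conditions: n-BuLi, THF, −78 °C; then 3, −78 °C; H2O
Reagents that add atoms: none
Why: Nucleophilic acyl substitution in which the lithium alkynide adds once to the lactone carbonyl (C6), because the lithium hemiketalate is stable at −78 °C and releases the hydroxy ynone only on quenching; C4 is not touched.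

Step 3
Reactants: 6 (6R)-6-(hydroxymethyl)-1-[(4-methoxyphenyl)methoxy]oct-7-en-2-yn-4-one
Product: 7 (6R)-6-({[tert-butyl(dimethyl)silyl]oxy}methyl)-1-[(4-methoxyphenyl)methoxy]oct-7-en-2-yn-4-one
Conditions: TBSCl, imidazole, CH2Cl2, 0 °C → rt
Reagents that add atoms: tert-butyldimethylsilyl chloride, CC(C)(C)[Si](C)(C)Cl
Why: Silyl ether formation at the primary C15 alcohol, which also removes the ring–chain equilibrium of the hydroxy ketone.

Step 4
Reactants: 7 (6R)-6-({[tert-butyl(dimethyl)silyl]oxy}methyl)-1-[(4-methoxyphenyl)methoxy]oct-7-en-2-yn-4-one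
Product: 8 (4R,6R)-6-({[tert-butyl(dimethyl)silyl]oxy}methyl)-1-[(4-methoxyphenyl)methoxy]oct-7-en-2-yn-4-ol
Conditions: Ru[(R,R)-TsDPEN](p-cymene) (cat.), iPrOH, rt
Reagents that add atoms: none
Why: Noyori asymmetric transfer hydrogenation of an alkynyl ketone, in which the (R,R)-catalyst distinguishes the alkynyl from the alkyl flank and should set C6 as R under catalyst control, independent of the remote C4 centre.

Step 5
Reactants: 8 (4R,6R)-6-({[tert-butyl(dimethyl)silyl]oxy}methyl)-1-[(4-methoxyphenyl)methoxy]oct-7-en-2-yn-4-ol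
Product: 10 (2Z,4R,6R)-6-({[tert-butyl(dimethyl)silyl]oxy}methyl)-2-iodo-1-[(4-methoxyphenyl)methoxy]octa-2,7-dien-4-ol, via cyclic vinylalanate 9 (not isolated)
Conditions: NaAlH2(OCH2CH2OCH3)2, THF, 0 °C; then I2, −78 °C
Reagents that add atoms: iodine, II
Why: Alkoxide-directed trans-hydroalumination of the propargylic alcohol (hydride to C7, aluminium to C11 in a five-membered chelate) followed by iodinolysis with retention gives the (Z)-iodoalkene with iodine on C11 cis to C6.

Step 6
Reactants: 10 (2Z,4R,6R)-6-({[tert-butyl(dimethyl)silyl]oxy}methyl)-2-iodo-1-[(4-methoxyphenyl)methoxy]octa-2,7-dien-4-ol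
Product: 11 (5R)-5-[(2R)-2-({[tert-butyl(dimethyl)silyl]oxy}methyl)but-3-en-1-yl]-3-{[(4-methoxyphenyl)methoxy]methyl}furan-2(5H)-one
Conditions: PdCl2(PPh3)2 (cat.), CO (balloon), K2CO3, THF, 40 °C
Reagents that add atoms: carbon monoxide, [C-]#[O+]
Why: Palladium-catalysed carbonylative lactonisation, in which oxidative addition into the C11–I bond, CO insertion and capture of the acylpalladium by the cis C6 hydroxyl close the butenolide and introduce C12, a sequence that under CO should outrun any Heck cyclisation onto the vinyl group.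

Step 7
Reactants: 11 (5R)-5-[(2R)-2-({[tert-butyl(dimethyl)silyl]oxy}methyl)but-3-en-1-yl]-3-{[(4-methoxyphenyl)methoxy]methyl}furan-2(5H)-one
Product: 12 (5R)-5-[(2R)-2-({[tert-butyl(dimethyl)silyl]oxy}methyl)but-3-en-1-yl]-3-(hydroxymethyl)furan-2(5H)-one
Conditions: DDQ, CH2Cl2/pH 7 buffer, 0 °C
Reagents that add atoms: none
Why: Oxidative cleavage of the p-methoxybenzyl ether by DDQ frees the C13 alcohol and leaves the silyl ether and the alkenes alone.

Step 8
Reactants: 12 (5R)-5-[(2R)-2-({[tert-butyl(dimethyl)silyl]oxy}methyl)but-3-en-1-yl]-3-(hydroxymethyl)furan-2(5H)-one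
Product: 13 (5R)-3-(bromomethyl)-5-[(2R)-2-({[tert-butyl(dimethyl)silyl]oxy}methyl)but-3-en-1-yl]furan-2(5H)-one
Conditions: CBr4, PPh3, CH2Cl2, 0 °C
Reagents that add atoms: carbon tetrabromide, BrC(Br)(Br)Br
Why: Appel bromination converts the primary allylic alcohol into the bromide under neutral conditions by SN2 displacement of the alkoxyphosphonium ion.

Step 9
Reactants: 14 methyl pent-4-enoate
Product: 16 methyl 2-formylpent-4-enoate, via lithium enolate 15 (not isolated)
Conditions: LiN(iPr)2, THF, −78 °C; HCO2CH3, −78 → 0 °C; aq. HCl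
Reagents that add atoms: methyl formate, COC=O
Why: Crossed Claisen condensation (α-formylation) of the ester enolate with methyl formate, in which the product is held as its stabilised enolate until acidification.

Step 10
Reactants: 16 methyl 2-formylpent-4-enoate
Product: 17 methyl (2E)-2-({[(trifluoromethyl)sulfonyl]oxy}methylidene)pent-4-enoate
Conditions: Tf2O, iPr2NEt, CH2Cl2, −78 °C
Reagents that add atoms: trifluoromethanesulfonic anhydride, O=S(=O)(OS(=O)(=O)C(F)(F)F)C(F)(F)F
Why: O-Triflation of the formyl ester enolate, where the non-chelating ammonium counter-ion should place the enolate oxygen trans to the ester and so favour the (E)-enol triflate (OTf cis to the future C9); any Z isomer is removed by chromatography.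

Step 11
Reactants: 17 methyl (2E)-2-({[(trifluoromethyl)sulfonyl]oxy}methylidene)pent-4-enoate
Product: 19 methyl (2E)-4-oxo-2-({[(trifluoromethyl)sulfonyl]oxy}methylidene)butanoate, via secondary ozonide 18 (not isolated)
Conditions: O3, CH2Cl2, −78 °C; then (CH3)2S
Reagents that add atoms: ozone, [O-][O+]=O
Why: Ozonolysis with reductive work-up cleaves only the terminal alkene, since the enol triflate alkene is deactivated by the ester and the sulfonate, and gives the C8 aldehyde, which is used at once.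

Step 12
Reactants: 13 (5R)-3-(bromomethyl)-5-[(2R)-2-({[tert-butyl(dimethyl)silyl]oxy}methyl)but-3-en-1-yl]furan-2(5H)-one; 19 methyl (2E)-4-oxo-2-({[(trifluoromethyl)sulfonyl]oxy}methylidene)butanoate
Product: 21 methyl (2E,4S)-4-hydroxy-4-{(2R,3R)-2-[(2R)-2-({[tert-butyl(dimethyl)silyl]oxy}methyl)but-3-en-1-yl]-4-methylidene-5-oxooxolan-3-yl}-2-({[(trifluoromethyl)sulfonyl]oxy}methylidene)butanoate, via allylindium reagent 20 (not isolated)
Conditions: In powder, THF/H2O, rt
Reagents that add atoms: none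
Why: Indium-mediated Barbier allylation in which the allylindium formed at C13 attacks the aldehyde through C7 in a six-membered chair transition state, anti to the C6 side chain (C7 set, trans-lactone) and, because the butenolide locks the allyl unit in the E-type geometry, with the aldehyde chain equatorial, which should give the (8S) alcohol and the exocyclic methylene lactone in the same event.

Step 13
Reactants: 21 methyl (2E,4S)-4-hydroxy-4-{(2R,3R)-2-[(2R)-2-({[tert-butyl(dimethyl)silyl]oxy}methyl)but-3-en-1-yl]-4-methylidene-5-oxooxolan-3-yl}-2-({[(trifluoromethyl)sulfonyl]oxy}methylidene)butanoate; 22 2-methylpropanoic acid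
Product: 23 methyl (2E,4R)-4-{(2R,3S)-2-[(2R)-2-({[tert-butyl(dimethyl)silyl]oxy}methyl)but-3-en-1-yl]-4-methylidene-5-oxooxolan-3-yl}-4-[(2-methylpropanoyl)oxy]-2-({[(trifluoromethyl)sulfonyl]oxy}methylidene)butanoate
Conditions: PPh3, DIAD (betaine preformed), toluene, 0 °C → rt
Reagents that add atoms: none
Why: Mitsunobu esterification in which isobutyrate displaces the C8 alkoxyphosphonium ion by SN2 with inversion, turning the (8S) alcohol into the required (8R) isobutyrate in one operation (the descriptor change at C7 is a priority effect only).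

Step 14
Reactants: 23 methyl (2E,4R)-4-{(2R,3S)-2-[(2R)-2-({[tert-butyl(dimethyl)silyl]oxy}methyl)but-3-en-1-yl]-4-methylidene-5-oxooxolan-3-yl}-4-[(2-methylpropanoyl)oxy]-2-({[(trifluoromethyl)sulfonyl]oxy}methylidene)butanoate
Product: 25 methyl (3aS,4R,6E,10S,11aR)-10-({[tert-butyl(dimethyl)silyl]oxy}methyl)-3-methylidene-4-[(2-methylpropanoyl)oxy]-2-oxo-2,3,3a,4,5,8,9,10,11,11a-decahydrocyclodeca[b]furan-6-carboxylate, via B-alkyl-9-BBN adduct 24 (not isolated)
Conditions: 9-BBN, THF, 0 °C → rt; then syringe-pump addition to PdCl2(dppf), AsPh3, Cs2CO3, DMF/THF/H2O, 45 °C, high dilution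
Reagents that add atoms: none
Why: 9-BBN adds anti-Markovnikov to the monosubstituted C2=C3 alkene (boron on C2), then zerovalent palladium inserts into the C1–O bond of the triflate, the base-activated borate transfers C2 to palladium and reductive elimination forms C1–C2. The closest known reaction type is the intramolecular B-alkyl Suzuki–Miyaura coupling of alkyl-9-BBN reagents with enol triflates, used for medium and large rings. The ten-membered ring is closed by C(sp2)–C(sp3) reductive elimination from an eleven-membered palladacycle, with the C1=C10 alkene ending endocyclic. No stereocentre is created: C4, C6, C7 and C8 are spectators, and the enoate geometry (C2 cis to C9) is inherited from the triflate because oxidative addition and reductive elimination are both stereoretentive. The step needs chemoselective hydroboration, secured by the large rate advantage of a terminal vinyl group over the conjugated C11=C13 and C1=C10 alkenes toward 9-BBN, and ring closure over oligomerisation, secured by slow addition at high dilution and by the trans-lactone and the cis C9/OTf arrangement, which turn the two chain ends toward each other.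

Step 15
Reactants: 25 methyl (3aS,4R,6E,10S,11aR)-10-({[tert-butyl(dimethyl)silyl]oxy}methyl)-3-methylidene-4-[(2-methylpropanoyl)oxy]-2-oxo-2,3,3a,4,5,8,9,10,11,11a-decahydrocyclodeca[b]furan-6-carboxylate
Product: 26 methyl (3aS,4R,6E,10S,11aR)-10-(hydroxymethyl)-3-methylidene-4-[(2-methylpropanoyl)oxy]-2-oxo-2,3,3a,4,5,8,9,10,11,11a-decahydrocyclodeca[b]furan-6-carboxylate
Conditions: HF·pyridine, pyridine/THF, 0 °C → rt
Reagents that add atoms: none
Why: Fluoride-mediated cleavage of the primary silyl ether under buffered acidic conditions, which spare the isobutyrate, the methyl ester and the base-sensitive α-methylene lactone.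

Compound list
1 | furan-2(5H)-one | O=C1OCC=C1 | starting material
2 | potassium vinyltrifluoroborate | [K+].C=C[B-](F)(F)F | starting material
3 | (4R)-4-ethenyloxolan-2-one | C=C[C@H]1CC(=O)OC1 | intermediate
4 | 1-methoxy-4-[(prop-2-yn-1-yloxy)methyl]benzene | C#CCOCc1ccc(OC)cc1 | starting material
5 | {3-[(4-methoxyphenyl)methoxy]prop-1-yn-1-yl}lithium | [Li]C#CCOCc1ccc(OC)cc1 | intermediate (not isolated)
6 | (6R)-6-(hydroxymethyl)-1-[(4-methoxyphenyl)methoxy]oct-7-en-2-yn-4-one | C=C[C@H](CO)CC(=O)C#CCOCc1ccc(OC)cc1 | intermediate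
7 | (6R)-6-({[tert-butyl(dimethyl)silyl]oxy}methyl)-1-[(4-methoxyphenyl)methoxy]oct-7-en-2-yn-4-one | C=C[C@H](CO[Si](C)(C)C(C)(C)C)CC(=O)C#CCOCc1ccc(OC)cc1 | intermediate
8 | (4R,6R)-6-({[tert-butyl(dimethyl)silyl]oxy}methyl)-1-[(4-methoxyphenyl)methoxy]oct-7-en-2-yn-4-ol | C=C[C@H](CO[Si](C)(C)C(C)(C)C)C[C@@H](O)C#CCOCc1ccc(OC)cc1 | intermediate
9 | sodium salt of the cyclic vinylalanate of 8 (five-membered C6–O–Al–C11=C7 ring, two 2-methoxyethoxy groups on aluminium) | [Na+].C=C[C@H](CO[Si](C)(C)C(C)(C)C)C[C@H]1O[Al-](OCCOC)(OCCOC)C(COCc2ccc(OC)cc2)=C1 | intermediate (not isolated)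
10 | (2Z,4R,6R)-6-({[tert-butyl(dimethyl)silyl]oxy}methyl)-2-iodo-1-[(4-methoxyphenyl)methoxy]octa-2,7-dien-4-ol | C=C[C@H](CO[Si](C)(C)C(C)(C)C)C[C@@H](O)/C=C(\I)COCc1ccc(OC)cc1 | intermediate
11 | (5R)-5-[(2R)-2-({[tert-butyl(dimethyl)silyl]oxy}methyl)but-3-en-1-yl]-3-{[(4-methoxyphenyl)methoxy]methyl}furan-2(5H)-one | C=C[C@H](CO[Si](C)(C)C(C)(C)C)C[C@H]1OC(=O)C(COCc2ccc(OC)cc2)=C1 | intermediate
12 | (5R)-5-[(2R)-2-({[tert-butyl(dimethyl)silyl]oxy}methyl)but-3-en-1-yl]-3-(hydroxymethyl)furan-2(5H)-one | C=C[C@H](CO[Si](C)(C)C(C)(C)C)C[C@H]1OC(=O)C(CO)=C1 | intermediate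
13 | (5R)-3-(bromomethyl)-5-[(2R)-2-({[tert-butyl(dimethyl)silyl]oxy}methyl)but-3-en-1-yl]furan-2(5H)-one | C=C[C@H](CO[Si](C)(C)C(C)(C)C)C[C@H]1OC(=O)C(CBr)=C1 | intermediate
14 | methyl pent-4-enoate | C=CCCC(=O)OC | starting material
15 | lithium 1-methoxypenta-1,4-dien-1-olate | C=CCC=C(O[Li])OC | intermediate (not isolated)
16 | methyl 2-formylpent-4-enoate (racemic) | C=CCC(C=O)C(=O)OC | intermediate
17 | methyl (2E)-2-({[(trifluoromethyl)sulfonyl]oxy}methylidene)pent-4-enoate | C=CC/C(C(=O)OC)=C\OS(=O)(=O)C(F)(F)F | intermediate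
18 | methyl (2E)-3-(1,2,4-trioxolan-3-yl)-2-({[(trifluoromethyl)sulfonyl]oxy}methylidene)propanoate | O1OC(C/C(C(=O)OC)=C\OS(=O)(=O)C(F)(F)F)OC1 | intermediate (not isolated)
19 | methyl (2E)-4-oxo-2-({[(trifluoromethyl)sulfonyl]oxy}methylidene)butanoate | O=CC/C(C(=O)OC)=C\OS(=O)(=O)C(F)(F)F | intermediate
20 | allylindium dibromide derived from 13 (indium on C13) | C=C[C@H](CO[Si](C)(C)C(C)(C)C)C[C@H]1OC(=O)C(C[In](Br)Br)=C1 | intermediate (not isolated)
21 | methyl (2E,4S)-4-hydroxy-4-{(2R,3R)-2-[(2R)-2-({[tert-butyl(dimethyl)silyl]oxy}methyl)but-3-en-1-yl]-4-methylidene-5-oxooxolan-3-yl}-2-({[(trifluoromethyl)sulfonyl]oxy}methylidene)butanoate | C=C1C(=O)O[C@H](C[C@@H](CO[Si](C)(C)C(C)(C)C)C=C)[C@H]1[C@@H](O)C/C(C(=O)OC)=C\OS(=O)(=O)C(F)(F)F | intermediate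
22 | 2-methylpropanoic acid (isobutyric acid) | CC(C)C(=O)O | starting material
23 | methyl (2E,4R)-4-{(2R,3S)-2-[(2R)-2-({[tert-butyl(dimethyl)silyl]oxy}methyl)but-3-en-1-yl]-4-methylidene-5-oxooxolan-3-yl}-4-[(2-methylpropanoyl)oxy]-2-({[(trifluoromethyl)sulfonyl]oxy}methylidene)butanoate | C=C1C(=O)O[C@H](C[C@@H](CO[Si](C)(C)C(C)(C)C)C=C)[C@H]1[C@H](OC(=O)C(C)C)C/C(C(=O)OC)=C\OS(=O)(=O)C(F)(F)F | intermediate
24 | 9-alkyl-9-borabicyclo[3.3.1]nonane formed from 23 (boron on C2) | C=C1C(=O)O[C@H](C[C@@H](CO[Si](C)(C)C(C)(C)C)CCB2C3CCCC2CCC3)[C@H]1[C@H](OC(=O)C(C)C)C/C(C(=O)OC)=C\OS(=O)(=O)C(F)(F)F | intermediate (not isolated)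
25 | methyl (3aS,4R,6E,10S,11aR)-10-({[tert-butyl(dimethyl)silyl]oxy}methyl)-3-methylidene-4-[(2-methylpropanoyl)oxy]-2-oxo-2,3,3a,4,5,8,9,10,11,11a-decahydrocyclodeca[b]furan-6-carboxylate | C=C1C(=O)O[C@@H]2C[C@@H](CO[Si](C)(C)C(C)(C)C)CC/C=C(/C(=O)OC)C[C@@H](OC(=O)C(C)C)[C@@H]12 | intermediate
26 | methyl (3aS,4R,6E,10S,11aR)-10-(hydroxymethyl)-3-methylidene-4-[(2-methylpropanoyl)oxy]-2-oxo-2,3,3a,4,5,8,9,10,11,11a-decahydrocyclodeca[b]furan-6-carboxylate | C=C1C(=O)O[C@@H]2C[C@@H](CO)CC/C=C(/C(=O)OC)C[C@@H](OC(=O)C(C)C)[C@@H]12 | target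

Total step count: 15 (steps 1–8 build the C2–C7/C11–C13/C15 bromobutenolide, steps 9–11 the C1/C8–C10/C14 aldehyde, steps 12–15 join them and finish).
Longest linear sequence: 12 steps (steps 1–8 and 12–15).

Steps most likely to fail

Step 14. Intermolecular coupling and oligomerisation may outrun closure of the strained ten-membered ring, or the alkylborane may be lost by protodeboronation or β-hydride elimination before transmetalation. The fallback sets out from compounds 11 and 17 and returns at compound 25: the C1–C2 bond is made intermolecularly and the ring is closed at C7–C8 by an intramolecular indium-mediated allylation, a mode of macrocyclisation established for germacranolides. The vinyl group of 11 is hydroborated with 9-BBN and the borane is coupled with enol triflate 17 (PdCl2(dppf), AsPh3, Cs2CO3, DMF/THF/H2O) to give the open-chain diene ester F1. DDQ removes the p-methoxybenzyl group to give the allylic alcohol F2, and CBr4 with PPh3 gives the allylic bromide F3. OsO4 (cat.) and NaIO4 with 2,6-lutidine cleave only the terminal alkene to give the bromo aldehyde F4. Indium metal in THF/H2O at high dilution should close the ring through the same chair-type transition state to the macrocyclic (8S) alcohol F5, and Mitsunobu esterification of F5 with acid 22 (PPh3, DIAD) inverts C8 and gives 25.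

Step 13. The activated C8 alcohol may eliminate toward C7 or C9 instead of being substituted, inversion may be incomplete, or the phosphine may attack the enol triflate. The fallback sets out from compound 13 and returns at compound 23: C8 is set directly in the required configuration through an open transition state, so that no inversion is needed. Bromide 13 is converted with Bu3SnCl and Zn in THF/aqueous NH4Cl into the allylstannane F6. Addition of F6 to aldehyde 19 promoted by BF3·OEt2 at −78 °C passes through an antiperiplanar open transition state, which is syn-selective for E-type allylstannanes and again anti to the C6 side chain, and should give the (8R) alcohol F7. Acylation of F7 with isobutyryl chloride (pyridine, DMAP, CH2Cl2) gives 23.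

Step 12. The β,γ-unsaturated aldehyde may enolise and isomerise before it is attacked, the new C8 alkoxide may displace the triflate or lactonise onto the C14 ester, and facial selectivity at C7 may erode. The fallback sets out from compound 13 and returns at compound 23: C1 is carried as a dimethyl acetal and the enol triflate is made last. Methyl 3,3-dimethoxypropanoate is allylated (LiN(iPr)2, allyl bromide, THF, −78 °C) to the acetal ester F8 and ozonised (O3; (CH3)2S) to the acetal aldehyde F9. Indium-mediated coupling of 13 with F9 gives the (8S) hydroxy lactone F10 as a mixture at C10, and Mitsunobu esterification with 22 gives the (8R) isobutyrate F11. LiBF4 in wet acetonitrile unmasks the formyl ester F12, and Tf2O with iPr2NEt at −78 °C gives 23.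

Further compounds
F1 | step 14 | methyl (2E,6S)-6-({[tert-butyl(dimethyl)silyl]oxy}methyl)-7-[(2R)-4-{[(4-methoxyphenyl)methoxy]methyl}-5-oxo-2,5-dihydrofuran-2-yl]-2-(prop-2-en-1-yl)hept-2-enoate | C=CC/C(C(=O)OC)=C\CC[C@H](CO[Si](C)(C)C(C)(C)C)C[C@H]1OC(=O)C(COCc2ccc(OC)cc2)=C1
F2 | step 14 | methyl (2E,6S)-6-({[tert-butyl(dimethyl)silyl]oxy}methyl)-7-[(2R)-4-(hydroxymethyl)-5-oxo-2,5-dihydrofuran-2-yl]-2-(prop-2-en-1-yl)hept-2-enoate | C=CC/C(C(=O)OC)=C\CC[C@H](CO[Si](C)(C)C(C)(C)C)C[C@H]1OC(=O)C(CO)=C1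
F3 | step 14 | methyl (2E,6S)-7-[(2R)-4-(bromomethyl)-5-oxo-2,5-dihydrofuran-2-yl]-6-({[tert-butyl(dimethyl)silyl]oxy}methyl)-2-(prop-2-en-1-yl)hept-2-enoate | C=CC/C(C(=O)OC)=C\CC[C@H](CO[Si](C)(C)C(C)(C)C)C[C@H]1OC(=O)C(CBr)=C1
F4 | step 14 | methyl (2E,6S)-7-[(2R)-4-(bromomethyl)-5-oxo-2,5-dihydrofuran-2-yl]-6-({[tert-butyl(dimethyl)silyl]oxy}methyl)-2-(2-oxoethyl)hept-2-enoate | O=CC/C(C(=O)OC)=C\CC[C@H](CO[Si](C)(C)C(C)(C)C)C[C@H]1OC(=O)C(CBr)=C1
F5 | step 14 | methyl (3aR,4S,6E,10S,11aR)-10-({[tert-butyl(dimethyl)silyl]oxy}methyl)-4-hydroxy-3-methylidene-2-oxo-2,3,3a,4,5,8,9,10,11,11a-decahydrocyclodeca[b]furan-6-carboxylate | C=C1C(=O)O[C@@H]2C[C@@H](CO[Si](C)(C)C(C)(C)C)CC/C=C(/C(=O)OC)C[C@H](O)[C@@H]12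
F6 | step 13 | (5R)-5-[(2R)-2-({[tert-butyl(dimethyl)silyl]oxy}methyl)but-3-en-1-yl]-3-[(tributylstannyl)methyl]furan-2(5H)-one | C=C[C@H](CO[Si](C)(C)C(C)(C)C)C[C@H]1OC(=O)C(C[Sn](CCCC)(CCCC)CCCC)=C1
F7 | step 13 | methyl (2E,4R)-4-hydroxy-4-{(2R,3R)-2-[(2R)-2-({[tert-butyl(dimethyl)silyl]oxy}methyl)but-3-en-1-yl]-4-methylidene-5-oxooxolan-3-yl}-2-({[(trifluoromethyl)sulfonyl]oxy}methylidene)butanoate (C8 epimer of 21) | C=C1C(=O)O[C@H](C[C@@H](CO[Si](C)(C)C(C)(C)C)C=C)[C@H]1[C@H](O)C/C(C(=O)OC)=C\OS(=O)(=O)C(F)(F)F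
F8 | step 12 | methyl 2-(dimethoxymethyl)pent-4-enoate (racemic) | C=CCC(C(OC)OC)C(=O)OC
F9 | step 12 | methyl 2-(dimethoxymethyl)-4-oxobutanoate (racemic) | O=CCC(C(OC)OC)C(=O)OC
F10 | step 12 | (8S) hydroxy lactone: analogue of 21 with C10 sp3 and C1 as dimethyl acetal (both C10 epimers; C4, C6, C7 as in 21) | C=C1C(=O)O[C@H](C[C@@H](CO[Si](C)(C)C(C)(C)C)C=C)[C@H]1[C@@H](O)CC(C(OC)OC)C(=O)OC
F11 | step 12 | (8R) isobutyrate: analogue of 23 with C10 sp3 and C1 as dimethyl acetal (both C10 epimers; C4, C6, C7, C8 as in 23) | C=C1C(=O)O[C@H](C[C@@H](CO[Si](C)(C)C(C)(C)C)C=C)[C@H]1[C@H](OC(=O)C(C)C)CC(C(OC)OC)C(=O)OC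
F12 | step 12 | formyl ester corresponding to 23 before triflation (C1 aldehyde, C10 sp3, both epimers, enol form present) | C=C1C(=O)O[C@H](C[C@@H](CO[Si](C)(C)C(C)(C)C)C=C)[C@H]1[C@H](OC(=O)C(C)C)CC(C=O)C(=O)OC
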